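**Retrosynthetic overview**

- Chain numbering: C1 is the carboxyl carbon and C9 a prenyl methyl; the furan carries the aryl group at C2' and the chain at C4'. The strategy rests on C5, a methine bonded to furan C4' and flanked by the prenyl C6H2 and by C4H2. C5–C4 can therefore be seen as a former vinyl group on the furan that takes the prenyl unit at C5 and boron at C4 in one enantioselective three-component coupling.
- The C4–B bond then carries the acid chain: the C3–C4 bond is formed by B-alkyl Suzuki–Miyaura coupling with methyl (Z)-3-iodobut-2-enoate, and the C3–H bond (3R) by ligand-controlled copper hydride 1,4-reduction.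
- The vinylfuran comes from 2,4-dibromofuran by two site-selective Suzuki–Miyaura couplings (aryl at C2' first, vinyl at C4' second). The arylboronic acid comes from hydroquinone by bis-MOM protection and directed ortho-lithiation.
- No ring is formed: the benzene ring and the furan are both purchased as aromatic rings.
- End game: saponification, then non-acidic MOM removal, so that the free hydroquinone never sees base or strong acid.

Key step: step 6

Assumption: the absolute sense of induction of the chiral ligands in steps 6 and 9 is assigned by analogy with vinylarene borylcupration and enoate hydrocupration and would be checked on the first run; both antipodes of each ligand are available, and the one delivering 5S and 3R is meant throughout.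

**Route**

Step 1
Reactants: 1 hydroquinone
Product: 2 1,4-bis(methoxymethoxy)benzene
Conditions: MOMCl (3 equiv), iPr2NEt (4 equiv), CH2Cl2/DMF, 0 °C to rt
Reagents that add atoms: chloromethyl methyl ether, COCCl
Why: O-alkylation of both phenols by the reactive α-chloro ether under amine base (Williamson-type acetal formation) should give the bis-MOM ether, which serves as both protecting and directing group.

Step 2
Reactants: 2 1,4-bis(methoxymethoxy)benzene
Product: 5 [2,5-bis(methoxymethoxy)phenyl]boronic acid, via aryllithium 3 (not isolated), via lithium aryltrimethoxyborate 4 (not isolated)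
Conditions: n-BuLi (1.2 equiv), TMEDA, THF, 0 °C; B(OMe)3 (2 equiv), −78 °C to rt; aq AcOH to pH 5–6, 0 °C
Reagents that add atoms: n-butyllithium, [Li]CCCC (lithium of 3 and 4); trimethyl borate, COB(OC)OC; water, O
Why: Directed ortho-metalation by the MOM oxygen (all four ring CH positions of 2 are equivalent), borate quench and mild hydrolysis should give the boronic acid without loss of the acetals.

Step 3
Reactants: 5 [2,5-bis(methoxymethoxy)phenyl]boronic acid; 6 2,4-dibromofuran
Product: 7 2-[2,5-bis(methoxymethoxy)phenyl]-4-bromofuran
Conditions: Pd(PPh3)4 (3 mol %), 2 M aq K2CO3, DME, 70 °C; 1.0 equiv of 5, 1.1 equiv of 6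
Reagents that add atoms: none
Why: Suzuki–Miyaura coupling in which zerovalent palladium inserts faster into the α (C2) C–Br bond of the furan than into the β (C4) C–Br bond, so one equivalent of boronic acid should give the 2-aryl-4-bromofuran.

Step 4
Reactants: 7 2-[2,5-bis(methoxymethoxy)phenyl]-4-bromofuran; 8 potassium vinyltrifluoroborate
Product: 9 2-[2,5-bis(methoxymethoxy)phenyl]-4-vinylfuran
Conditions: Pd(OAc)2 (3 mol %), SPhos (6 mol %), K2CO3 (3 equiv), THF/H2O (10:1), 60 °C, trace BHT; product kept cold, acid-free and used promptly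
Reagents that add atoms: none
Why: Suzuki–Miyaura vinylation with an electron-rich dialkylbiarylphosphine that activates the less reactive β-bromofuran at moderate temperature, which limits dimerisation of the diene-like vinylfuran.

Step 5
Reactants: 10 prenol (3-methylbut-2-en-1-ol)
Product: 11 tert-butyl 3-methylbut-2-en-1-yl carbonate
Conditions: Boc2O (1.2 equiv), Bu4NHSO4 (cat.), 30% aq NaOH, CH2Cl2, 0 °C to rt
Reagents that add atoms: di-tert-butyl dicarbonate, CC(C)(C)OC(=O)OC(=O)OC(C)(C)C
Why: Phase-transfer O-acylation of the primary allylic alcohol gives the mixed carbonate, whose ionisation later releases CO2 and the tert-butoxide that turns over the copper cycle.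

Step 6
Reactants: 9 2-[2,5-bis(methoxymethoxy)phenyl]-4-vinylfuran; 11 tert-butyl 3-methylbut-2-en-1-yl carbonate
Product: 12 2-[(2S)-2-{5-[2,5-bis(methoxymethoxy)phenyl]furan-3-yl}-5-methylhex-4-en-1-yl]-4,4,5,5-tetramethyl-1,3,2-dioxaborolane
Conditions: CuCl (5 mol %), (R)-tert-butyl 2-(diphenylphosphino)phenyl sulfoxide (6 mol %, hand per the assumption), Pd(dppf)Cl2 (3 mol %), KOtBu (20 mol %), B2pin2 (1.5 equiv), 11 (1.5 equiv), THF, 0 °C to rt, argon
Reagents that add atoms: bis(pinacolato)diboron, CC1(C)OB(OC1(C)C)B1OC(C)(C)C(C)(C)O1
Why: A chiral-ligand copper boryl, formed from the copper tert-butoxide and B2pin2, adds across the vinyl group of 9 with boron on the terminal carbon (future C4) and copper on the furylic carbon (future C5), where the furan stabilises the C–Cu bond as an arene does in a styrene. In parallel Pd(dppf) ionises carbonate 11 to a 1,1-dimethylallyl palladium cation with loss of CO2 and tert-butoxide, the furylic alkylcopper transmetalates to it stereospecifically, and reductive elimination at the unsubstituted CH2 terminus forms C5–C6 and returns both metals. This is the known copper/palladium cooperative enantioselective allylboration of vinylarenes with B2pin2 and allyl carbonates, applied here to a vinylfuran and a prenyl donor; no ring is closed. The C5 stereocentre (S) is controlled only by the chiral ligand on copper in the enantiofacial borylcupration, since 9 has no other stereocentre. The step needs boron-terminal regiochemistry, secured by conjugation of the alkene with the furan, and linear rather than reverse-prenyl coupling, secured by the steric difference between the CH2 and CMe2 termini of the allyl ligand.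

Step 7
Reactants: 13 methyl but-2-ynoate
Product: 14 methyl (Z)-3-iodobut-2-enoate
Conditions: NaI (1.6 equiv), AcOH, 115 °C
Reagents that add atoms: sodium iodide, [Na+].[I-]
Why: Conjugate addition of iodide to the ynoate followed by trans protonation (anti hydroiodination) should give the Z-iodoenoate as a single geometric isomer.

Step 8
Reactants: 12 the (S)-pinacol boronate; 14 methyl (Z)-3-iodobut-2-enoate
Product: 15 methyl (2Z,5R)-5-{5-[2,5-bis(methoxymethoxy)phenyl]furan-3-yl}-3,8-dimethylnona-2,7-dienoate
Conditions: Pd(OAc)2 (5 mol %), RuPhos (10 mol %), K3PO4 (3 equiv), toluene/H2O (10:1), 80 °C, degassed; 1.3 equiv of 14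
Reagents that add atoms: none
Why: B-alkyl Suzuki–Miyaura coupling: oxidative addition of the alkenyl iodide proceeds with retention of the Z geometry, and the bulky dialkylbiarylphosphine promotes transmetalation of the primary alkyl boronate over β-hydride elimination. C5 is untouched; its descriptor changes from S to R only because the CIP priorities change.

Step 9
Reactants: 15 the (2Z,5R)-dienoate
Product: 16 methyl (3R,5S)-5-{5-[2,5-bis(methoxymethoxy)phenyl]furan-3-yl}-3,8-dimethylnon-7-enoate
Conditions: Cu(OAc)2·H2O (5 mol %), (R)-DTBM-SEGPHOS (5.5 mol %, hand per the assumption), (EtO)2MeSiH (3 equiv), t-BuOH (2 equiv), toluene, 0 °C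
Reagents that add atoms: none
Why: Copper hydride asymmetric conjugate reduction: the bisphosphine-ligated copper hydride delivers hydride to C3 on the face chosen by the ligand, so 3R is reagent-controlled on the geometrically pure Z-enoate with little bias from remote C5. tert-Butanol protonates the copper enolate, and the isolated trisubstituted alkene and the furan are not substrates for copper hydride.

Step 10
Reactants: 16 the (3R,5S)-methyl ester
Product: 18 (3R,5S)-5-{5-[2,5-bis(methoxymethoxy)phenyl]furan-3-yl}-3,8-dimethylnon-7-enoic acid, via lithium carboxylate 17 (not isolated)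
Conditions: LiOH (3 equiv), THF/MeOH/H2O, rt; then cold 0.5 M aq HCl to pH 4–5, 0 °C
Reagents that add atoms: lithium hydroxide, [Li+].[OH-]
Why: Ester saponification; the MOM acetals, the furan and the alkene are stable to hydroxide and to the brief, cold, weakly acidic work-up, and neither stereocentre is epimerisable (C3 is β to the carboxyl group).

Step 11
Reactants: 18 the bis-MOM acid
Product: 20 (3R,5S)-5-[5-(2,5-dihydroxyphenyl)furan-3-yl]-3,8-dimethylnon-7-enoic acid (CNP0531232.1), via tris(trimethylsilyl) derivative 19 (not isolated)
Conditions: TMSOTf (6 equiv), 2,2'-bipyridyl (9 equiv), CH2Cl2, 0 °C to rt, argon; then H2O, rt; degassed solvents for work-up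
Reagents that add atoms: trimethylsilyl trifluoromethanesulfonate, C[Si](C)(C)OS(=O)(=O)C(F)(F)F (silyl groups of 19)
Why: Silyl triflate/2,2'-bipyridyl cleavage of aryl MOM ethers: the buffered silyl triflate converts each aryl acetal into an aryl silyl ether and a methoxymethyl-bipyridinium salt, and water then frees the phenols and the transiently silylated acid. No strong Brønsted acid is present that could cyclise the prenyl group onto the furan, and no methanol that could re-esterify the acid.

**Compound list**

1 | hydroquinone | Oc1ccc(O)cc1 | starting material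
2 | 1,4-bis(methoxymethoxy)benzene | COCOc1ccc(OCOC)cc1 | intermediate
3 | [2,5-bis(methoxymethoxy)phenyl]lithium | [Li]c1cc(OCOC)ccc1OCOC | intermediate
4 | lithium [2,5-bis(methoxymethoxy)phenyl]trimethoxyborate | [Li+].CO[B-](OC)(OC)c1cc(OCOC)ccc1OCOC | intermediate
5 | [2,5-bis(methoxymethoxy)phenyl]boronic acid | COCOc1ccc(OCOC)c(B(O)O)c1 | intermediate
6 | 2,4-dibromofuran | Brc1coc(Br)c1 | starting material
7 | 2-[2,5-bis(methoxymethoxy)phenyl]-4-bromofuran | COCOc1ccc(OCOC)c(-c2cc(Br)co2)c1 | intermediate
8 | potassium vinyltrifluoroborate | C=C[B-](F)(F)F.[K+] | starting material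
9 | 2-[2,5-bis(methoxymethoxy)phenyl]-4-vinylfuran | C=Cc1coc(-c2cc(OCOC)ccc2OCOC)c1 | intermediate
10 | prenol (3-methylbut-2-en-1-ol) | CC(C)=CCO | starting material
11 | tert-butyl 3-methylbut-2-en-1-yl carbonate | CC(C)=CCOC(=O)OC(C)(C)C | intermediate
12 | 2-[(2S)-2-{5-[2,5-bis(methoxymethoxy)phenyl]furan-3-yl}-5-methylhex-4-en-1-yl]-4,4,5,5-tetramethyl-1,3,2-dioxaborolane | CC(C)=CC[C@H](CB1OC(C)(C)C(C)(C)O1)c1coc(-c2cc(OCOC)ccc2OCOC)c1 | intermediate
13 | methyl but-2-ynoate | CC#CC(=O)OC | starting material
14 | methyl (Z)-3-iodobut-2-enoate | C/C(I)=C/C(=O)OC | intermediate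
15 | methyl (2Z,5R)-5-{5-[2,5-bis(methoxymethoxy)phenyl]furan-3-yl}-3,8-dimethylnona-2,7-dienoate | CC(C)=CC[C@H](C/C(C)=C\C(=O)OC)c1coc(-c2cc(OCOC)ccc2OCOC)c1 | intermediate
16 | methyl (3R,5S)-5-{5-[2,5-bis(methoxymethoxy)phenyl]furan-3-yl}-3,8-dimethylnon-7-enoate | CC(C)=CC[C@H](C[C@@H](C)CC(=O)OC)c1coc(-c2cc(OCOC)ccc2OCOC)c1 | intermediate
17 | lithium (3R,5S)-5-{5-[2,5-bis(methoxymethoxy)phenyl]furan-3-yl}-3,8-dimethylnon-7-enoate | [Li+].CC(C)=CC[C@H](C[C@@H](C)CC(=O)[O-])c1coc(-c2cc(OCOC)ccc2OCOC)c1 | intermediate
18 | (3R,5S)-5-{5-[2,5-bis(methoxymethoxy)phenyl]furan-3-yl}-3,8-dimethylnon-7-enoic acid | CC(C)=CC[C@H](C[C@@H](C)CC(=O)O)c1coc(-c2cc(OCOC)ccc2OCOC)c1 | intermediate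
19 | trimethylsilyl (3R,5S)-5-{5-[2,5-bis(trimethylsilyloxy)phenyl]furan-3-yl}-3,8-dimethylnon-7-enoate | CC(C)=CC[C@H](C[C@@H](C)CC(=O)O[Si](C)(C)C)c1coc(-c2cc(O[Si](C)(C)C)ccc2O[Si](C)(C)C)c1 | intermediate
20 | (3R,5S)-5-[5-(2,5-dihydroxyphenyl)furan-3-yl]-3,8-dimethylnon-7-enoic acid (CNP0531232.1) | CC(C)=CC[C@H](C[C@@H](C)CC(=O)O)c1coc(-c2cc(O)ccc2O)c1 | target

**Step count**

Total steps: 11. Longest linear sequence: 9 steps (steps 1, 2, 3, 4, 6, 8, 9, 10, 11 from hydroquinone).

**Steps most likely to fail**

1. Step 6 (three-component borylallylation).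
   - What may go wrong: the copper boryl may be intercepted by the allyl-palladium species before it adds to the alkene (direct prenyl–boron coupling); the furylic copper may be protonated (net hydroboration); the prenyl-palladium may lose a proton to give isoprene; or facial discrimination on a furan-conjugated alkene may be poorer than on a styrene.
   - Fallback: it sets out from 7 and comes back at 12, and sets C5 by enantioselective protoboration of a 1,1-disubstituted alkene.
   - Miyaura borylation of 7 (Pd(dppf)Cl2, KOAc, B2pin2, dioxane, 90 °C) should give 2-{5-[2,5-bis(methoxymethoxy)phenyl]furan-3-yl}-4,4,5,5-tetramethyl-1,3,2-dioxaborolane F1.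
   - Copper-catalysed (CuI) substitution of 2,3-dibromopropene by 2-methylprop-1-enylmagnesium bromide should give 2-bromo-5-methylhexa-1,4-diene F2.
   - Suzuki–Miyaura coupling of F1 with F2 (Pd(PPh3)4, aq K3PO4, dioxane) should give 2-[2,5-bis(methoxymethoxy)phenyl]-4-(5-methylhexa-1,4-dien-2-yl)furan F3.
   - Enantioselective copper-catalysed protoboration of the aryl-conjugated 1,1-disubstituted alkene of F3 (CuCl, chiral sulfonate-bearing N-heterocyclic carbene from its imidazolinium salt, KOtBu, B2pin2, MeOH, THF, −50 °C) should place boron on the terminal carbon and hydrogen on C5 and return boronate 12. The isolated trisubstituted alkene is inert to the copper boryl.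

2. Step 8 (B-alkyl Suzuki–Miyaura coupling).
   - What may go wrong: transmetalation of the β-branched primary alkyl pinacol boronate may be slow, so that protodeboronation, base-induced degradation of the iodoenoate, or Z-to-E isomerisation of the enoate competes.
   - Fallback: it sets out from 12 and comes back at 15, and replaces boron by zinc as the transmetalating metal.
   - Oxidation of 12 (NaBO3·4H2O, THF/H2O) should give (2S)-2-{5-[2,5-bis(methoxymethoxy)phenyl]furan-3-yl}-5-methylhex-4-en-1-ol F4.
   - Appel iodination (I2, PPh3, imidazole, CH2Cl2, 0 °C) should give the primary iodide 2-[2,5-bis(methoxymethoxy)phenyl]-4-[(2S)-1-iodo-5-methylhex-4-en-2-yl]furan F5.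
   - Zinc insertion (activated Zn dust, LiCl, THF) should give the alkylzinc iodide F6.
   - Negishi coupling of F6 with 14 (Pd(OAc)2, SPhos, THF, rt) should give enoate 15 with retention of the Z geometry.

3. Step 9 (copper hydride 1,4-reduction).
   - What may go wrong: the catalyst may discriminate incompletely between the methyl and primary-alkyl β-substituents (a matched or mismatched pairing with remote C5), or the enoate may partly isomerise from Z to E before hydride transfer; either would erode the configurational purity at C3.
   - Fallback: it sets out from 12 and comes back at 16, and introduces the C3 methyl group as the nucleophile instead of the C3 hydrogen.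
   - Boronate 12 is taken through the alcohol F4 and the iodide F5 to the alkylzinc iodide F6 as above.
   - Negishi coupling of F6 with methyl (E)-3-iodoacrylate should give methyl (2E,5S)-5-{5-[2,5-bis(methoxymethoxy)phenyl]furan-3-yl}-8-methylnona-2,7-dienoate F7.
   - Copper-catalysed asymmetric conjugate addition of MeMgBr (CuI, Tol-BINAP of the appropriate hand, t-BuOMe, −20 °C) should give ester 16. Here the catalyst distinguishes hydrogen from alkyl at the β-carbon, not methyl from alkyl.

Further compounds
F1 | step 6 | 2-{5-[2,5-bis(methoxymethoxy)phenyl]furan-3-yl}-4,4,5,5-tetramethyl-1,3,2-dioxaborolane | COCOc1ccc(OCOC)c(-c2cc(B3OC(C)(C)C(C)(C)O3)co2)c1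
F2 | step 6 | 2-bromo-5-methylhexa-1,4-diene | C=C(Br)CC=C(C)C
F3 | step 6 | 2-[2,5-bis(methoxymethoxy)phenyl]-4-(5-methylhexa-1,4-dien-2-yl)furan | C=C(CC=C(C)C)c1coc(-c2cc(OCOC)ccc2OCOC)c1
F4 | step 8 | (2S)-2-{5-[2,5-bis(methoxymethoxy)phenyl]furan-3-yl}-5-methylhex-4-en-1-ol | CC(C)=CC[C@H](CO)c1coc(-c2cc(OCOC)ccc2OCOC)c1
F5 | step 8 | 2-[2,5-bis(methoxymethoxy)phenyl]-4-[(2S)-1-iodo-5-methylhex-4-en-2-yl]furan | CC(C)=CC[C@H](CI)c1coc(-c2cc(OCOC)ccc2OCOC)c1
F6 | step 8 | [(2S)-2-{5-[2,5-bis(methoxymethoxy)phenyl]furan-3-yl}-5-methylhex-4-en-1-yl]zinc iodide | CC(C)=CC[C@H](C[Zn]I)c1coc(-c2cc(OCOC)ccc2OCOC)c1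
F7 | step 9 | methyl (2E,5S)-5-{5-[2,5-bis(methoxymethoxy)phenyl]furan-3-yl}-8-methylnona-2,7-dienoate | CC(C)=CC[C@H](C/C=C/C(=O)OC)c1coc(-c2cc(OCOC)ccc2OCOC)c1
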